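**Retrosynthetic overview** (azulene locants of the target: C1 side chain, C3a CH3, C5 OAc, C6 =CH2, C8a H; side-chain carbons primed)
1. End game: the C5 acetate by selective acetylation, the side chain by cross metathesis of a C2' allyl carbinol made from a C1 acetyl group, and C1–H by conjugate reduction of a 1-acetylcyclopentene.
2. Enabling feature: C3, C2, C1, C2' and the C2' methyl become an isoprene unit once the C1–C2 bond is exchanged for a C2–C2' bond (a 1-acetylcyclopentene is the ozonolysis/aldol contraction product of a 4-methylcyclohexene); this unit spans the ring-fusion bond C3a–C8a, whose CH3 and H are trans and whose C3a carries C4.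
3. That cyclohexene is the Diels–Alder adduct of isoprene and an (E)-2-methyl-2-enal with C4 as formyl carbon: C3–C3a and C1–C8a form together, the E geometry becomes the trans ring fusion, and a chiral Lewis acid sets the quaternary centre and the absolute configuration.
4. The seven-membered ring is closed at C5–C6 by an intramolecular Nozaki–Hiyama–Kishi reaction of a 2-bromoalkene with the one-carbon-homologated aldehyde, which gives the C5–OH and the C6 methylidene at once.
5. Ring order: cyclohexene (temporary, step 3), then cycloheptane (step 5), then cyclopentene by contraction of the cyclohexene (steps 7 and 8).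

Key step: step 3

Assumption on the chemistry: the oxazaborolidinium catalyst derived from (R)-α,α-diphenylprolinol is taken to shield the Cα-Re face of s-trans 6 (formyl C–H···O binding model for 2-substituted enals), so that the diene adds to the Cα-Si face; if the opposite sense is found, the (S)-configured catalyst is used and nothing else changes.

**Step 1**
Reactants: 1 acetaldehyde N,N-dimethylhydrazone; 2 2,3-dibromoprop-1-ene
Product: 4 4-bromopent-4-enal, via alkylated hydrazone 3 (not isolated)
Conditions: LiN(iPr)2, THF, 0 °C; 2, −78 → 0 °C; then 1 M aq HCl/pentane, rt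
Reagents that add atoms: water, `O`
Why: Azaenolate alkylation of the lithiated dimethylhydrazone at the allylic CH2Br of 2 (SN2) leaves the vinylic bromide untouched, and two-phase acid hydrolysis then frees the aldehyde; no stereocentre is formed.

**Step 2**
Reactants: 4 4-bromopent-4-enal; 5 2-(triphenyl-λ5-phosphanylidene)propanal
Product: 6 (2E)-6-bromo-2-methylhepta-2,6-dienal
Conditions: toluene, 80 °C
Reagents that add atoms: none
Why: Wittig olefination with a formyl-stabilised ylide runs under thermodynamic control and should give the (E)-2-methyl-2-enal, the geometry that later becomes the trans ring fusion.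

**Step 3**
Reactants: 6 (2E)-6-bromo-2-methylhepta-2,6-dienal; 7 isoprene (2-methylbuta-1,3-diene)
Product: 8 (1S,6S)-6-(3-bromobut-3-en-1-yl)-1,4-dimethylcyclohex-3-ene-1-carbaldehyde
Conditions: 7 (5 equiv), 20 mol % of the Tf2NH salt of (R)-1-(2-methylphenyl)-3,3-diphenyltetrahydro-1H,3H-pyrrolo[1,2-c][1,3,2]oxazaborole, CH2Cl2, −78 → −20 °C
Reagents that add atoms: none
Why: The chiral oxazaborolidinium ion binds the formyl oxygen of s-trans 6 and the diene adds in a concerted, asynchronous, Lewis acid-catalysed [4+2] cycloaddition. The closest known reaction type is the catalytic enantioselective Diels–Alder reaction of 2-substituted enals (methacrolein, tiglic aldehyde) with 2-substituted butadienes under cationic oxazaborolidine catalysis. The one ring closed, a 4-methylcyclohexene that serves as a temporary ring, closes by intermolecular suprafacial–suprafacial cycloaddition that forms its C1–C2 and C5–C6 bonds (the later C3a–C3 and C8a–C1 bonds of the target) together. The relative configuration of the quaternary centre C1 and of C6 follows from the E geometry of 6, which is transferred stereospecifically so that formyl and bromobutenyl stay trans and CH3 and H end up trans, while the absolute configuration (1S,6S) follows from the catalyst shielding the Cα-Re face. The step needs "para" regioselectivity, secured because the formyl group sits on the methyl-bearing carbon so that the larger LUMO coefficient at Cβ pairs with the more nucleophilic C1 of isoprene, and it needs chemoselectivity, secured because the 2-bromoalkene is not an activated dienophile.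

**Step 4**
Reactants: 8 (1S,6S)-6-(3-bromobut-3-en-1-yl)-1,4-dimethylcyclohex-3-ene-1-carbaldehyde
Product: 10 2-[(1R,6S)-6-(3-bromobut-3-en-1-yl)-1,4-dimethylcyclohex-3-en-1-yl]acetaldehyde, via enol ether 9 (not isolated)
Conditions: Ph3P(CH2OMe)Cl, KN(SiMe3)2, THF, 0 °C → rt; then 2 M aq HCl, THF, rt
Reagents that add atoms: (methoxymethyl)triphenylphosphonium chloride, `COC[P+](c1ccccc1)(c1ccccc1)c1ccccc1.[Cl-]`; water, `O`
Why: Wittig methoxymethylenation of the non-enolisable neopentylic aldehyde followed by acid hydrolysis of the enol ether is the standard one-carbon homologation, and neither stereocentre can epimerise.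

**Step 5**
Reactants: 10 2-[(1R,6S)-6-(3-bromobut-3-en-1-yl)-1,4-dimethylcyclohex-3-en-1-yl]acetaldehyde
Product: 11 (4aR,6S,9aS)-2,4a-dimethyl-7-methylidene-4,4a,5,6,7,8,9,9a-octahydro-1H-benzo[7]annulen-6-ol
Conditions: CrCl2 (8 equiv), NiCl2 (5 mol %), DMSO, 0.005 M, rt → 50 °C
Reagents that add atoms: none
Why: In this intramolecular Nozaki–Hiyama–Kishi reaction zerovalent nickel inserts into the C–Br bond, the alkenyl group passes to trivalent chromium and adds chemoselectively to the aldehyde, which closes the seven-membered ring and gives the 2-methylidene alcohol directly; the chromium alkoxide should take the equatorial site of a chair-like transition state, away from the axial angular methyl, which sets the 6S carbinol (OH trans to CH3).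

**Step 6**
Reactants: 11 (4aR,6S,9aS)-2,4a-dimethyl-7-methylidene-4,4a,5,6,7,8,9,9a-octahydro-1H-benzo[7]annulen-6-ol
Product: 12 (4aR,6S,9aS)-2,4a-dimethyl-7-methylidene-4,4a,5,6,7,8,9,9a-octahydro-1H-benzo[7]annulen-6-yl acetate
Conditions: Ac2O, pyridine, 4-(dimethylamino)pyridine (cat.), CH2Cl2, 0 °C → rt
Reagents that add atoms: acetic anhydride, `CC(=O)OC(C)=O`
Why: Nucleophile-catalysed acetylation of the secondary allylic alcohol; the acetate blocks lactol formation and deactivates the neighbouring 1,1-disubstituted alkene for the next step.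

**Step 7**
Reactants: 12 (4aR,6S,9aS)-2,4a-dimethyl-7-methylidene-4,4a,5,6,7,8,9,9a-octahydro-1H-benzo[7]annulen-6-yl acetate
Product: 14 (1S,5S,6S)-6-methyl-2-methylidene-6-(2-oxoethyl)-5-(2-oxopropyl)cycloheptyl acetate, via ozonide 13 (not isolated)
Conditions: O3 (1.0 equiv, Sudan red 7B end point), CH2Cl2, −78 °C; then PPh3, −78 °C → rt
Reagents that add atoms: ozone, `[O-][O+]=O`
Why: In this chemoselective ozonolysis the electrophilic ozone should attack the electron-rich trisubstituted ring alkene much faster than the 1,1-disubstituted alkene deactivated by the allylic acetate, so one equivalent dosed to a dye end point and reductive work-up of the ozonide give the 1,6-keto aldehyde without touching a stereocentre.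

**Step 8**
Reactants: 14 (1S,5S,6S)-6-methyl-2-methylidene-6-(2-oxoethyl)-5-(2-oxopropyl)cycloheptyl acetate
Product: 17 1-[(3aR,5S,8aR)-5-hydroxy-3a-methyl-6-methylidene-3,3a,4,5,6,7,8,8a-octahydroazulen-1-yl]ethan-1-one, via aldol adduct 15 (not isolated), via enone acetate 16 (not isolated)
Conditions: KOH (3 equiv), MeOH/H2O 4:1, 0 °C → rt
Reagents that add atoms: none
Why: Base-mediated intramolecular aldol condensation (five-membered ring closure by the ketone methylene enolate on the more electrophilic aldehyde, then E1cB dehydration) completes the ring contraction to the conjugated acetylcyclopentene, the aldehyde-enolate mode being disfavoured by its neopentylic α-carbon; hydroxide also saponifies the acetate, and neither ring-fusion centre bears an acidic hydrogen.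

**Step 9**
Reactants: 17 1-[(3aR,5S,8aR)-5-hydroxy-3a-methyl-6-methylidene-3,3a,4,5,6,7,8,8a-octahydroazulen-1-yl]ethan-1-one
Product: 18 1-[(1S,3aR,5S,8aS)-5-hydroxy-3a-methyl-6-methylidenedecahydroazulen-1-yl]ethan-1-one
Conditions: [(Ph3P)CuH]6 (0.4 equiv), H2O (5 equiv), degassed toluene, rt
Reagents that add atoms: none
Why: Conjugate reduction with the monovalent copper hydride delivers hydride to C2 and spares the isolated alkene; water should protonate the copper enolate at C1 under kinetic control from the α-face, opposite the pseudo-axial angular methyl, which places the acetyl group cis to that methyl (1S).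

**Step 10**
Reactants: 18 1-[(1S,3aR,5S,8aS)-5-hydroxy-3a-methyl-6-methylidenedecahydroazulen-1-yl]ethan-1-one
Product: 19 (1S,3aR,5S,8aS)-1-[(2S)-2-hydroxypent-4-en-2-yl]-3a-methyl-6-methylidenedecahydroazulen-5-ol
Conditions: allylmagnesium bromide (3 equiv), THF, −78 °C; sat. aq NH4Cl
Reagents that add atoms: allylmagnesium bromide, `C=CC[Mg]Br`
Why: Grignard 1,2-addition under Felkin–Anh control: with C8a as the large α-substituent anti to the incoming allyl group and the nucleophile passing the C1 hydrogen, the Si face of the ketone should be attacked to give the (2S)-carbinol; one equivalent of reagent is spent on the C5 hydroxyl.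

**Step 11**
Reactants: 19 (1S,3aR,5S,8aS)-1-[(2S)-2-hydroxypent-4-en-2-yl]-3a-methyl-6-methylidenedecahydroazulen-5-ol; 20 2-methylbut-3-en-2-ol
Product: 21 (2S,4E)-2-[(1S,3aR,5S,8aS)-5-hydroxy-3a-methyl-6-methylidenedecahydroazulen-1-yl]-6-methylhept-4-ene-2,6-diol
Conditions: 20 (10 equiv), second-generation Grubbs catalyst (H2IMes)(PCy3)Cl2Ru=CHPh (5 mol %), CH2Cl2, 40 °C
Reagents that add atoms: none
Why: Olefin cross metathesis of the terminal alkene with the tertiary allylic alcohol 20 should be E-selective under thermodynamic control, and the hindered 1,1-disubstituted exocyclic alkene should not enter the catalytic cycle.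

**Step 12**
Reactants: 21 (2S,4E)-2-[(1S,3aR,5S,8aS)-5-hydroxy-3a-methyl-6-methylidenedecahydroazulen-1-yl]-6-methylhept-4-ene-2,6-diol
Product: 22 (1S,3aR,5S,8aS)-1-[(2S,4E)-2,6-dihydroxy-6-methylhept-4-en-2-yl]-3a-methyl-6-methylidenedecahydroazulen-5-yl acetate (CNP0290154.1)
Conditions: Ac2O (1.5 equiv), pyridine, rt
Reagents that add atoms: acetic anhydride, `CC(=O)OC(C)=O`
Why: Acetylation without an acyl-transfer catalyst distinguishes the secondary C5 alcohol from the two tertiary alcohols, which should stay inert; no stereocentre is affected.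

**Compound list**
1 | acetaldehyde N,N-dimethylhydrazone | `CC=NN(C)C` | starting material
2 | 2,3-dibromoprop-1-ene | `C=C(Br)CBr` | starting material
3 | 4-bromopent-4-enal N,N-dimethylhydrazone (not isolated) | `C=C(Br)CCC=NN(C)C` | intermediate
4 | 4-bromopent-4-enal | `C=C(Br)CCC=O` | intermediate
5 | 2-(triphenyl-λ5-phosphanylidene)propanal | `CC(C=O)=P(c1ccccc1)(c1ccccc1)c1ccccc1` | starting material
6 | (2E)-6-bromo-2-methylhepta-2,6-dienal | `C=C(Br)CC/C=C(\C)C=O` | intermediate
7 | isoprene (2-methylbuta-1,3-diene) | `C=CC(C)=C` | starting material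
8 | (1S,6S)-6-(3-bromobut-3-en-1-yl)-1,4-dimethylcyclohex-3-ene-1-carbaldehyde | `C=C(Br)CC[C@H]1CC(C)=CC[C@]1(C)C=O` | intermediate
9 | (4S,5S)-5-(3-bromobut-3-en-1-yl)-4-(2-methoxyethenyl)-1,4-dimethylcyclohex-1-ene, E/Z mixture at the enol ether (not isolated) | `C=C(Br)CC[C@H]1CC(C)=CC[C@]1(C)C=COC` | intermediate
10 | 2-[(1R,6S)-6-(3-bromobut-3-en-1-yl)-1,4-dimethylcyclohex-3-en-1-yl]acetaldehyde | `C=C(Br)CC[C@H]1CC(C)=CC[C@]1(C)CC=O` | intermediate
11 | (4aR,6S,9aS)-2,4a-dimethyl-7-methylidene-4,4a,5,6,7,8,9,9a-octahydro-1H-benzo[7]annulen-6-ol (trans-fused; OH trans to the angular CH3) | `C=C1CC[C@H]2CC(C)=CC[C@]2(C)C[C@@H]1O` | intermediate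
12 | (4aR,6S,9aS)-2,4a-dimethyl-7-methylidene-4,4a,5,6,7,8,9,9a-octahydro-1H-benzo[7]annulen-6-yl acetate | `C=C1CC[C@H]2CC(C)=CC[C@]2(C)C[C@@H]1OC(C)=O` | intermediate
13 | secondary ozonide of 12 (1,2,4-trioxolane across the former ring C=C; mixture of isomers at the two trioxolane carbons; not isolated) | `C=C1CC[C@H]2CC3(C)OOC(O3)C[C@]2(C)C[C@@H]1OC(C)=O` | intermediate
14 | (1S,5S,6S)-6-methyl-2-methylidene-6-(2-oxoethyl)-5-(2-oxopropyl)cycloheptyl acetate | `C=C1CC[C@@H](CC(C)=O)[C@](C)(CC=O)C[C@@H]1OC(C)=O` | intermediate
15 | aldol adduct: 1-acetyl-2-hydroxy-3a-methyl-6-methylidenedecahydroazulen-5-yl acetate, trans-fused, retained centres as in 14, mixture at C1 and C2 (not isolated) | `C=C1CC[C@H]2C(C(C)=O)C(O)C[C@]2(C)C[C@@H]1OC(C)=O` | intermediate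
16 | (3aR,5S,8aR)-1-acetyl-3a-methyl-6-methylidene-3,3a,4,5,6,7,8,8a-octahydroazulen-5-yl acetate (not isolated) | `C=C1CC[C@H]2C(C(C)=O)=CC[C@]2(C)C[C@@H]1OC(C)=O` | intermediate
17 | 1-[(3aR,5S,8aR)-5-hydroxy-3a-methyl-6-methylidene-3,3a,4,5,6,7,8,8a-octahydroazulen-1-yl]ethan-1-one | `C=C1CC[C@H]2C(C(C)=O)=CC[C@]2(C)C[C@@H]1O` | intermediate
18 | 1-[(1S,3aR,5S,8aS)-5-hydroxy-3a-methyl-6-methylidenedecahydroazulen-1-yl]ethan-1-one | `C=C1CC[C@H]2[C@@H](C(C)=O)CC[C@]2(C)C[C@@H]1O` | intermediate
19 | (1S,3aR,5S,8aS)-1-[(2S)-2-hydroxypent-4-en-2-yl]-3a-methyl-6-methylidenedecahydroazulen-5-ol | `C=C1CC[C@H]2[C@@H]([C@@](C)(O)CC=C)CC[C@]2(C)C[C@@H]1O` | intermediate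
20 | 2-methylbut-3-en-2-ol | `C=CC(C)(C)O` | starting material
21 | (2S,4E)-2-[(1S,3aR,5S,8aS)-5-hydroxy-3a-methyl-6-methylidenedecahydroazulen-1-yl]-6-methylhept-4-ene-2,6-diol | `C=C1CC[C@H]2[C@@H]([C@@](C)(O)C/C=C/C(C)(C)O)CC[C@]2(C)C[C@@H]1O` | intermediate
22 | (1S,3aR,5S,8aS)-1-[(2S,4E)-2,6-dihydroxy-6-methylhept-4-en-2-yl]-3a-methyl-6-methylidenedecahydroazulen-5-yl acetate | `C=C1CC[C@H]2[C@@H]([C@@](C)(O)C/C=C/C(C)(C)O)CC[C@]2(C)C[C@@H]1OC(C)=O` | target

**Step count and risks**
Total step count: 12. Longest linear sequence: 12 steps (1 and 2 to 22).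

The three steps most likely to fail:

Step 3. What may go wrong: sluggish cycloaddition of the trisubstituted enal, acid-induced oligomerisation of isoprene, or weak facial discrimination by the catalyst, leading to low enantiomeric purity. Fallback (racemic cycloaddition and enzymatic resolution in place of asymmetric catalysis): it sets out from 6 and 7, which with Me2AlCl in CH2Cl2 at −78 → 0 °C should give the racemic aldehyde F1. This is taken through steps 4 and 5 unchanged, by way of the racemic enol ether F2 (not isolated) and the racemic homologated aldehyde F3, to the racemic alcohol F4. Acylation of F4 with vinyl acetate and Burkholderia cepacia lipase in tert-butyl methyl ether at 30 °C, stopped near half conversion, should by the empirical rule for lipase acylation of secondary alcohols convert the (6R)-alcohol into the enantiomeric acetate F5 and leave 11, which is separated and comes back to the route at 11. If the enzyme prefers the (6S)-alcohol, the acetate formed is 12 itself and the fallback returns at 12.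

Step 9. What may go wrong: protonation of the enolate from the β-face, or epimerisation at C1 after protonation toward the probably more stable 1-epimer. Fallback (masking of the exocyclic alkene and heterogeneous hydrogenation in place of hydride reduction and protonation): it sets out from 17. Hydroxyl-directed epoxidation with VO(acac)2 and tert-butyl hydroperoxide in CH2Cl2 should convert only the allylic-alcohol alkene into the spiro-epoxide F6. Hydrogenation over palladium on carbon (Pd/C, H2, ethyl acetate) should then add both hydrogens to the enone from the α-face, opposite the angular methyl, to give the saturated epoxy ketone F7. Deoxygenation of the oxirane with triphenylphosphine selenide and trifluoroacetic acid in CH2Cl2 at rt restores the methylidene group, and the fallback comes back to the route at 18.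

Step 10. What may go wrong: poor facial discrimination in the fast allyl Grignard addition, giving a mixture of C2' epimers. Fallback (reagent control in place of substrate control): it sets out from 18, which is treated in ether at −78 °C with enantiopure B-allyl-10-phenyl-9-borabicyclo[3.3.2]decane, taking the antipode that adds to the Si face of methyl ketones, followed by oxidative work-up; it comes back to the route at 19 and makes no new compound.

**Further compounds**
F1 | step 3 | racemic 8 (1:1 mixture of 8 and its enantiomer) | `C=C(Br)CC[C@H]1CC(C)=CC[C@]1(C)C=O.C=C(Br)CC[C@@H]1CC(C)=CC[C@@]1(C)C=O`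
F2 | step 3 | racemic 9 (1:1 mixture of 9 and its enantiomer, E/Z mixture, not isolated) | `C=C(Br)CC[C@H]1CC(C)=CC[C@]1(C)C=COC.C=C(Br)CC[C@@H]1CC(C)=CC[C@@]1(C)C=COC`
F3 | step 3 | racemic 10 (1:1 mixture of 10 and its enantiomer) | `C=C(Br)CC[C@H]1CC(C)=CC[C@]1(C)CC=O.C=C(Br)CC[C@@H]1CC(C)=CC[C@@]1(C)CC=O`
F4 | step 3 | racemic 11 (1:1 mixture of 11 and its enantiomer) | `C=C1CC[C@H]2CC(C)=CC[C@]2(C)C[C@@H]1O.C=C1CC[C@@H]2CC(C)=CC[C@@]2(C)C[C@H]1O`
F5 | step 3 | (4aS,6R,9aR)-2,4a-dimethyl-7-methylidene-4,4a,5,6,7,8,9,9a-octahydro-1H-benzo[7]annulen-6-yl acetate (enantiomer of 12) | `C=C1CC[C@@H]2CC(C)=CC[C@@]2(C)C[C@H]1OC(C)=O`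
F6 | step 9 | spiro-epoxide of 17 (C6 methylidene converted into an oxirane whose oxygen is cis to the C5 hydroxyl) | `C1O[C@@]12CC[C@H]3C(C(C)=O)=CC[C@]3(C)C[C@@H]2O`
F7 | step 9 | spiro-epoxide of 18 (same oxirane; C1 acetyl cis to the angular methyl) | `C1O[C@@]12CC[C@H]3[C@@H](C(C)=O)CC[C@]3(C)C[C@@H]2O`
F0 | step 10 | none | none
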